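All runs stem from a simulated flask for an exercise.

At 40 h I read the elm flask, which has been followed so far and stays in its bath; birch is the earlier, cooler run.

common to all: free catalyst 0.2 mol%

| run | substrate | temperature | remark | time |
|---|---|---|---|---|
| elm | 0.070 M | 110 °C | the very flask that is asked about, followed so far |  |
| birch | 0.11 M | 95 °C | run made earlier |  |
| flask | 0.070 M | 110 °C |  | 40 h |

| run | time / h | target / % |
|---|---|---|
| elm | 2.50 | 37 |
| elm | 5.00 | 37 |
| elm | 10.0 | 49 |
| elm | 15.0 | 48 |
| elm | 30.0 | 48 |
| birch | 0.833 | 15 |
| birch | 2.00 | 26 |
| birch | 3.00 | 28 |
| birch | 4.00 | 28 |

(standard deviation of a reading: 2 percentage points)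

- red: at 40 h add free catalyst, 50.0% of the amount charged, then wait 12 h
- teal: change nothing and wait 12 h more
- grey: at 40 h raise the temperature by 10 K, then wait 12 h
- blue: at 40 h take out 90% of the target then present, then wait 12 h

- target, in percent of the substrate first charged, at 40 h
- which option adds most target ("none" when 2 percentage points or less is all one gets) (red / teal / grey / blue / none)
- target present, with what was taken out counted in, in percent of the substrate first charged, after teal
- target present, with what was taken out counted in, in percent of the substrate first charged, after grey

- what is taken out of target is counted as made
- on the list of suspects stand: 2 free catalyst -> spent catalyst; substrate -> intermediate; free catalyst + intermediate -> free catalyst + target; substrate -> uncatalysed product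
- additions bring no volume worth counting

I look at the rate of target in elm and at nothing else. Up to the first reading it averages 0.148 /h of the charge. From there to 10.0 h it averages 0.0160 /h, slower by a factor of 9.25. From 10.0 h to 30.0 h the readings are flat, so the rate can't be told from the scatter of their difference, 0.00141 /h, a further factor of 11.3.

If catalyst dies in pairs, as the first suspect says, free catalyst late in a run falls as one over the time. Rate times time then falls slowly, and a late gain is counted per factor e of time. I call this the creep number, the size of creep that the flat readings can hide per factor e of time: 2.6 percentage points.

The late readings average 48.3%, and the creep number adds about 0.75 points up to 40 h. By this reckoning, waiting a further 12 h in elm adds about 0.68 points, which is less than the margin. The suspect step to target has free catalyst as a factor in its rate, so my choice is red.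

The forecast says 49% now, 49.5% after teal, 50.5% after grey, and red as best: “Only fresh catalyst can turn stranded intermediate into target”.

    2 free catalyst → spent catalyst (k = 1200 /M/min, Ea = 62.0 kJ/mol)
    substrate → intermediate (k = 0.100 /min, Ea = 122 kJ/mol)
    free catalyst + intermediate → free catalyst + target (k = 870 /M/min, Ea = 52.0 kJ/mol)
    substrate → uncatalysed product (k = 0.0780 /min, Ea = 103 kJ/mol)
    (constants at 110 °C)

Elm gives 49.2% at 40 h, 49.8% after teal and 50.1% after grey, and red adds 5.8 points, so the forecast held. Teal adds 0.63 points against my 0.68 points. A neighbour flask with elm's charge and temperature, read at 10 h, stands at 44.6%, and from there the creep number carries 3.6 points up to 40 h, where elm shows 4.6 points. At 40 h elm holds intermediate at 7.01% of the substrate charged, and 0.124% of the catalyst charged is still free. In the run without the second-order catalyst death, the gain from red falls from 5.8 points to 0 points.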